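**Retrosynthetic overview**
1. The C6–Cl bond comes from SN2 chlorination of the (6R)-allylic alcohol. That alcohol comes from Felkin–Anh 1,2-reduction of a ten-membered α-methylene ketone.
2. The ten-membered ring is closed last, at C5–C6. A cathodic Ni-catalysed coupling joins the C5 alkenyl bromide to the activated C6 carboxyl group.
3. The seco-acid is built by a chelation-controlled C9–C10 Mukaiyama aldol (West cyclohexanone + East lactone aldehyde). C11 methylenation, 12α-hydroxylation and OH-directed 11,20-epoxidation follow.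
4. West half from (−)-myrtenal: 1,2-addition (C2), anodic allylic oxidation (C11=O), cuprate addition (C1), cyclobutane fragmentation, Criegee rearrangement (C14–OAc).
5. East half: the γ-lactone (C6–C9, C17, C19) is bought as (−)-garcinia acid. Ring order: lactone and six-membered ring bought, then spiro-epoxide, then ten-membered ring.

Numbering: briarane numbering throughout. Six-membered ring = C1, C10–C14; C15 = methyl on C1; C20 on C11; chain = C2–C9; C16 on C5; lactone = C7–O–C19(=O)–C17(C18)–C8.
Assumption: (−)-myrtenal, (−)-garcinia acid (hydroxycitric acid lactone from Garcinia extract) and 3-bromobut-3-en-1-ol are taken as commercial.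

**Step 1**
Reactants: 1 3-bromobut-3-en-1-ol
Product: 2 2-bromo-4-iodobut-1-ene
Conditions: I2, PPh3, imidazole, CH2Cl2, 0 °C to rt
Reagents that add atoms: iodine, II
Why: Appel-type iodination (SN2 on the alkoxyphosphonium salt) of a primary alcohol that leaves the alkenyl bromide untouched; no stereocentre is involved.

**Step 2**
Reactants: 2 2-bromo-4-iodobut-1-ene; 3 (1R,5S)-(−)-myrtenal
Product: 5 (1S)-4-bromo-1-[(1R,5S)-6,6-dimethylbicyclo[3.1.1]hept-2-en-2-yl]pent-4-en-1-ol, via (3-bromobut-3-en-1-yl)lithium 4 (not isolated)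
Conditions: 2, t-BuLi (2.1 equiv), Et2O/pentane, −78 °C, 10 min; then 3, −78 °C; H2O
Reagents that add atoms: tert-butyllithium, [Li]C(C)(C)C (lithium of 4 only)
Why: Fast sp3 I/Li exchange (the alkenyl bromide is slower) followed by 1,2-addition to the enal, in which the s-trans enal is attacked on the face opposite the CMe2 bridge to set C2 (S); the minor epimer is removed by chromatography.

**Step 3**
Reactants: 5 C2 carbinol
Product: 6 tert-butyldimethylsilyl ether of 5
Conditions: TBSCl, imidazole, DMF, rt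
Reagents that add atoms: tert-butyldimethylsilyl chloride, CC(C)(C)[Si](C)(C)Cl
Why: Standard silylation that turns the γ-oxygen into a poor leaving group, so the later cuprate adds instead of reductively eliminating; no stereocentre is touched.

**Step 4**
Reactants: 6 TBS ether
Product: 7 verbenone-type enone (C11 ketone conjugated to C10=C1; C2–OTBS side chain on C1; pinane stereocentres unchanged)
Conditions: undivided cell, RVC anode/Ni cathode, constant current, Cl4NHPI (20 mol %), t-BuOOH (1.5 equiv), pyridine, LiClO4, acetone, rt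
Reagents that add atoms: tert-butyl hydroperoxide, CC(C)(C)OO
Why: Known N-oxyl-mediated electrochemical allylic C–H oxidation (the α-pinene to verbenone type) at the aligned, unhindered ring CH2, while C2–H is shielded by the OTBS group and the bromoalkene is deactivated.

**Step 5**
Reactants: 7 enone
Product: 9 C10-bromo pinane ketone with quaternary C1 (C15 methyl anti to the CMe2 bridge, C2 chain syn to it, Br anti to the bridge), via trimethylsilyl enol ether 8 (not isolated)
Conditions: MeLi (2.4 equiv), CuI (1.2 equiv), Et2O, 0 °C; 7, TMSCl, THF, −78 to −30 °C; quick NaHCO3 wash; crude 8, NBS, THF, −78 to 0 °C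
Reagents that add atoms: lithium dimethylcuprate (made from methyllithium, [Li]C, and CuI), [Li+].C[Cu-]C; chlorotrimethylsilane, C[Si](C)(C)Cl (silyl group of 8 only); N-bromosuccinimide, O=C1CCC(=O)N1Br
Why: TMSCl-accelerated Gilman conjugate addition delivers methyl from the face opposite the CMe2 bridge (sets C1), and bromination of the regiodefined enol silane stores the C10 enolate position for step 13.

**Step 6**
Reactants: 9 pinane bromoketone
Product: 11 monocyclic bromoketone (C11 ketone, C10–Br, C14 α-isopropenyl, C2–OAc), via C11(12)-enol acetate 10 (not isolated)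
Conditions: Ac2O, BF3·OEt2 (0.5 equiv), Zn(OAc)2 (0.2 equiv), CH2Cl2, 0 °C to rt; NaHCO3 wash; crude 10, K2CO3 (0.1 equiv), MeOH, 0 °C, 15 min
Reagents that add atoms: acetic anhydride, CC(=O)OC(C)=O
Why: Lewis-acid cyclobutane fragmentation of a nopinone-type ketone breaks C12–CMe2 to give the enol acetate and a tertiary cation that loses a proton to isopropenyl, with in situ silyl-to-acetate exchange at C2 and selective methanolysis of the labile enol acetate; C14 keeps its bought configuration because none of its bonds is broken.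

**Step 7**
Reactants: 11 isopropenyl bromoketone
Product: 13 West fragment (2,14-diacetoxy C10-bromo C11-ketone with the C5 alkenyl bromide), via α-methoxy hydroperoxide 12 (not isolated)
Conditions: O3 (1 equiv, Sudan III end point), CH2Cl2/MeOH, −78 °C; concentrate; Ac2O, Et3N, DMAP (cat.), CH2Cl2, 0 to 40 °C
Reagents that add atoms: ozone, [O-][O+]=O; methanol, CO (methoxy group of 12 only)
Why: Ozonolysis selective for the electron-rich isopropenyl group over the 2-bromoalkene, then Criegee rearrangement of the acylated α-methoxy hydroperoxide, in which C14 migrates to oxygen with retention to give the 14α-acetate.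

**Step 8**
Reactants: 14 (2S,3S)-(−)-garcinia acid
Product: 15 bis[2-(trimethylsilyl)ethyl] (2S,3S)-3-hydroxy-5-oxotetrahydrofuran-2,3-dicarboxylate
Conditions: Me3SiCH2CH2OH (2.5 equiv), DCC (2.2 equiv), DMAP (0.1 equiv), CH2Cl2, 0 °C to rt
Reagents that add atoms: 2-(trimethylsilyl)ethanol, C[Si](C)(C)CCO
Why: Steglich esterification of both acids; C8 (lactone C3) is bought with the target configuration and is not touched.

**Step 9**
Reactants: 15 bis-TMSE ester
Product: 16 (2S,3S,4R)-4-methyl lactone diester (C18 methyl cis to 8-OH)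
Conditions: LDA (2.1 equiv), THF/DMPU, −78 °C; MeI, −78 to −40 °C; AcOH
Reagents that add atoms: iodomethane, CI
Why: Fráter–Seebach-type alkylation of the alkoxide/lactone-enolate dianion at the less hindered CH2, with MeI entering from the face opposite both ester groups (the OH face) to set C17.

**Step 10**
Reactants: 16 (2S,3S,4R)-diester
Product: 17 (2R,3S,4R)-diester (C6 ester trans to C9 ester)
Conditions: DBU (0.2 equiv), toluene, 40 °C
Reagents that add atoms: none
Why: Base-mediated epimerisation α to the C6 ester relieves the cis-vicinal diester strain, so C7 is set under thermodynamic control by the bought C8 centre.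

**Step 11**
Reactants: 17 (2R,3S,4R)-diester
Product: 18 2-(trimethylsilyl)ethyl (2R,3R,4R)-3-hydroxy-3-(hydroxymethyl)-4-methyl-5-oxotetrahydrofuran-2-carboxylate
Conditions: BH3·SMe2 (1.1 equiv), NaBH4 (5 mol %), THF, 0 °C to rt; aqueous work-up
Reagents that add atoms: none
Why: Hydroxyl-directed borane reduction (malate-type α-hydroxy-ester selectivity through a five-membered alkoxyborane) reduces only the C9 ester and spares the C6 ester and the lactone.

**Step 12**
Reactants: 18 diol
Product: 19 East aldehyde, 2-(trimethylsilyl)ethyl (2R,3S,4R)-3-formyl-3-hydroxy-4-methyl-5-oxotetrahydrofuran-2-carboxylate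
Conditions: Dess–Martin periodinane, CH2Cl2, 0 °C to rt; used at once
Reagents that add atoms: none
Why: Dess–Martin oxidation of the only oxidisable (primary) alcohol gives a non-enolisable α-hydroxy aldehyde, so no stereocentre is at risk.

**Step 13**
Reactants: 13 West bromoketone; 19 East aldehyde
Product: 22 seco-briarane 2,9,14-triacetate (C11 ketone, free 8-OH, C6 TMSE ester, C5 alkenyl bromide), via West trimethylsilyl enol ether 20 (not isolated), via C9 aldol 21 (not isolated)
Conditions: 13, Zn, TMSCl, THF, 0 °C, filter; 19, MgBr2·OEt2 (3 equiv), CH2Cl2, −40 to 0 °C; aqueous wash; crude 21, Ac2O, pyridine, DMAP (cat.), 0 °C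
Reagents that add atoms: chlorotrimethylsilane, C[Si](C)(C)Cl (silyl group of 20 only); acetic anhydride, CC(=O)OC(C)=O
Why: Reductive silylation gives the C10 enol silane regiospecifically, and the chelation-controlled Mukaiyama aldol (Mg bridging 8-OH and the aldehyde, attack from the smaller C17 side, open transition state with C8 turned away from quaternary C1 and C9 ending equatorial) sets C9 and C10 in a matched sense; acetylation stops at the secondary 9-OH.

**Step 14**
Reactants: 22 C11 ketone
Product: 23 11(20)-exomethylene compound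
Conditions: Zn, CH2Br2, TiCl4 (pre-aged Takai–Lombardo reagent), THF/CH2Cl2, 0 °C to rt
Reagents that add atoms: dibromomethane, BrCBr
Why: Non-basic Takai–Lombardo methylenation is selective for the ketone over esters and lactone and avoids E1cB loss of the β-acetoxy group, so C10 is not epimerised.

**Step 15**
Reactants: 23 exomethylene compound
Product: 24 12α-allylic alcohol
Conditions: SeO2 (0.3 equiv), t-BuOOH (2 equiv), CH2Cl2, 0 °C to rt
Reagents that add atoms: tert-butyl hydroperoxide, CC(C)(C)OO
Why: SeO2 ene/[2,3]-sigmatropic allylic hydroxylation removes the axial C12–Hα and returns oxygen to the same α face (as in 7α-hydroxylation of labd-8(17)-enes), preferring CH2 over the hindered C10–H and ignoring the deactivated bromoalkene.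

**Step 16**
Reactants: 24 12α-allylic alcohol
Product: 25 11α,20-epoxy-12α-ol
Conditions: VO(acac)2 (5 mol %), t-BuOOH (1.3 equiv), CH2Cl2, 0 °C
Reagents that add atoms: tert-butyl hydroperoxide, CC(C)(C)OO
Why: Vanadium-catalysed hydroxyl-directed epoxidation delivers oxygen syn to the axial 12α-OH (also the face away from the axial C15 methyl), which sets C11 and leaves the bromoalkene untouched.

**Step 17**
Reactants: 25 epoxy alcohol
Product: 26 2,9,12,14-tetraacetate TMSE ester
Conditions: Ac2O, pyridine, DMAP (cat.), 0 °C to rt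
Reagents that add atoms: acetic anhydride, CC(=O)OC(C)=O
Why: Acetylation of the only secondary alcohol; the hindered tertiary 8-OH does not react.

**Step 18**
Reactants: 26 TMSE ester
Product: 27 seco-acid (free C6 carboxylic acid)
Conditions: TBAF (1.5 equiv), THF, 0 °C; pH 4.5 KH2PO4 buffer
Reagents that add atoms: none
Why: Fluoride-induced β-elimination of the 2-(trimethylsilyl)ethyl ester is orthogonal to the four acetates, the lactone and the epoxide.

**Step 19**
Reactants: 27 seco-acid
Product: 29 ten-membered α-methylene ketone (6-oxo-5(16)-ene briarane), via mixed pivalic anhydride 28 (not isolated)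
Conditions: PivCl, Et3N, THF, −20 °C; then syringe-pump addition (final 2 mM) to NiBr2·dme (20 mol %), dtbbpy (24 mol %), Bu4NBr, DMA, undivided cell, Zn(+)/Ni foam(−), 3 mA constant current, rt
Reagents that add atoms: pivaloyl chloride, CC(C)(C)C(=O)Cl (pivaloyl group of 28 only)
Why: Proposed new method: cathodically generated Ni(0) should add oxidatively to the C5 alkenyl bromide, be reduced at the cathode to alkenyl–Ni(I), insert into the less hindered acyl C–O bond of the mixed anhydride and eliminate reductively to forge C5–C6 and close the ten-membered ring, with the current metering the low-valent nickel so that slow substrate addition keeps the coupling intramolecular; the closest known reaction types are Zn/Mn-driven Ni-catalysed reductive ketone and enone syntheses from organic (pseudo)halides with activated carboxylic acid derivatives and Ni-electrocatalytic cross-electrophile coupling, neither shown for an alkenyl bromide/anhydride pair in a medium-ring closure; no stereocentre is formed and C7 stays in its more stable trans arrangement.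

**Step 20**
Reactants: 29 macrocyclic enone
Product: 30 (6R)-allylic alcohol
Conditions: NaBH4, CeCl3·7H2O, MeOH/CH2Cl2, −78 °C
Reagents that add atoms: none
Why: Luche 1,2-reduction under Felkin–Anh control by C7 (C7–O perpendicular to the carbonyl, hydride from the ring periphery) gives the 6,7-syn relationship, i.e. the C6 epimer needed for inversion.

**Step 21**
Reactants: 30 (6R)-allylic alcohol
Product: 31 target CNP0349227.2
Conditions: PPh3, hexachloroacetone, CH2Cl2, −20 to 0 °C
Reagents that add atoms: hexachloroacetone, O=C(C(Cl)(Cl)Cl)C(Cl)(Cl)Cl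
Why: Appel-type (PPh3/hexachloroacetone) chlorination of a secondary allylic alcohol proceeds by direct SN2 with inversion to the (6S)-chloride, because the electron-withdrawing C7 lactone oxygen disfavours ionisation and SN2′ transposition; the tertiary 8-OH is inert.

**Compound list**
1 | 3-bromobut-3-en-1-ol | C=C(Br)CCO | starting material
2 | 2-bromo-4-iodobut-1-ene | C=C(Br)CCI | intermediate
3 | (1R,5S)-(−)-myrtenal | O=CC1=CC[C@H]2C[C@@H]1C2(C)C | starting material
4 | (3-bromobut-3-en-1-yl)lithium | [Li]CCC(Br)=C | intermediate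
5 | (1S)-4-bromo-1-[(1R,5S)-6,6-dimethylbicyclo[3.1.1]hept-2-en-2-yl]pent-4-en-1-ol | C=C(Br)CC[C@H](O)C1=CC[C@H]2C[C@@H]1C2(C)C | intermediate
6 | TBS ether of 5 | C=C(Br)CC[C@H](O[Si](C)(C)C(C)(C)C)C1=CC[C@H]2C[C@@H]1C2(C)C | intermediate
7 | verbenone-type enone (C11 ketone) | C=C(Br)CC[C@H](O[Si](C)(C)C(C)(C)C)C1=CC(=O)[C@H]2C[C@@H]1C2(C)C | intermediate
8 | pinane TMS enol ether, C1 quaternary (C15 anti to the CMe2 bridge) | C=C(Br)CC[C@H](O[Si](C)(C)C(C)(C)C)[C@@]1(C)[C@@H]2C[C@@H](C2(C)C)C(O[Si](C)(C)C)=C1 | intermediate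
9 | C10-bromo pinane ketone | C=C(Br)CC[C@H](O[Si](C)(C)C(C)(C)C)[C@@]1(C)[C@@H]2C[C@@H](C2(C)C)C(=O)[C@@H]1Br | intermediate
10 | ring-opened C11(12)-enol acetate, C14 isopropenyl, C2 acetate | C=C(Br)CC[C@H](OC(C)=O)[C@@]1(C)[C@@H](C(C)=C)CC=C(OC(C)=O)[C@@H]1Br | intermediate
11 | monocyclic C14-isopropenyl C10-bromo C11-ketone, C2 acetate | C=C(Br)CC[C@H](OC(C)=O)[C@@]1(C)[C@@H](C(C)=C)CCC(=O)[C@@H]1Br | intermediate
12 | α-methoxy hydroperoxide on C14 (epimers at the peroxyketal carbon) | C=C(Br)CC[C@H](OC(C)=O)[C@@]1(C)[C@@H](C(C)(OC)OO)CCC(=O)[C@@H]1Br | intermediate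
13 | West fragment, 2,14-diacetoxy C10-bromo C11-ketone | C=C(Br)CC[C@H](OC(C)=O)[C@@]1(C)[C@@H](OC(C)=O)CCC(=O)[C@@H]1Br | intermediate
14 | (2S,3S)-(−)-garcinia acid | OC(=O)[C@]1(O)CC(=O)O[C@@H]1C(O)=O | starting material
15 | bis-TMSE (2S,3S)-diester | C[Si](C)(C)CCOC(=O)[C@]1(O)CC(=O)O[C@@H]1C(=O)OCC[Si](C)(C)C | intermediate
16 | (2S,3S,4R)-4-methyl diester | C[Si](C)(C)CCOC(=O)[C@]1(O)[C@@H](C)C(=O)O[C@@H]1C(=O)OCC[Si](C)(C)C | intermediate
17 | (2R,3S,4R)-4-methyl diester | C[Si](C)(C)CCOC(=O)[C@]1(O)[C@@H](C)C(=O)O[C@H]1C(=O)OCC[Si](C)(C)C | intermediate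
18 | (2R,3R,4R)-3-(hydroxymethyl) lactone TMSE ester | OC[C@]1(O)[C@@H](C)C(=O)O[C@H]1C(=O)OCC[Si](C)(C)C | intermediate
19 | East aldehyde, (2R,3S,4R) | O=C[C@]1(O)[C@@H](C)C(=O)O[C@H]1C(=O)OCC[Si](C)(C)C | intermediate
20 | West C10(11)-TMS enol ether | C=C(Br)CC[C@H](OC(C)=O)[C@@]1(C)[C@@H](OC(C)=O)CCC(O[Si](C)(C)C)=C1 | intermediate
21 | C9 aldol (free 8,9-diol, C11 ketone) | C=C(Br)CC[C@H](OC(C)=O)[C@@]1(C)[C@@H](OC(C)=O)CCC(=O)[C@@H]1[C@H](O)[C@]1(O)[C@@H](C)C(=O)O[C@H]1C(=O)OCC[Si](C)(C)C | intermediate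
22 | seco 2,9,14-triacetate, C11 ketone | C=C(Br)CC[C@H](OC(C)=O)[C@@]1(C)[C@@H](OC(C)=O)CCC(=O)[C@@H]1[C@H](OC(C)=O)[C@]1(O)[C@@H](C)C(=O)O[C@H]1C(=O)OCC[Si](C)(C)C | intermediate
23 | seco 11(20)-ene | C=C(Br)CC[C@H](OC(C)=O)[C@@]1(C)[C@@H](OC(C)=O)CCC(=C)[C@@H]1[C@H](OC(C)=O)[C@]1(O)[C@@H](C)C(=O)O[C@H]1C(=O)OCC[Si](C)(C)C | intermediate
24 | seco 12α-ol | C=C(Br)CC[C@H](OC(C)=O)[C@@]1(C)[C@@H](OC(C)=O)C[C@@H](O)C(=C)[C@@H]1[C@H](OC(C)=O)[C@]1(O)[C@@H](C)C(=O)O[C@H]1C(=O)OCC[Si](C)(C)C | intermediate
25 | seco 11α,20-epoxy-12α-ol | C=C(Br)CC[C@H](OC(C)=O)[C@@]1(C)[C@@H](OC(C)=O)C[C@@H](O)[C@]2(CO2)[C@@H]1[C@H](OC(C)=O)[C@]1(O)[C@@H](C)C(=O)O[C@H]1C(=O)OCC[Si](C)(C)C | intermediate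
26 | seco tetraacetate TMSE ester | C=C(Br)CC[C@H](OC(C)=O)[C@@]1(C)[C@@H](OC(C)=O)C[C@@H](OC(C)=O)[C@]2(CO2)[C@@H]1[C@H](OC(C)=O)[C@]1(O)[C@@H](C)C(=O)O[C@H]1C(=O)OCC[Si](C)(C)C | intermediate
27 | seco-acid | C=C(Br)CC[C@H](OC(C)=O)[C@@]1(C)[C@@H](OC(C)=O)C[C@@H](OC(C)=O)[C@]2(CO2)[C@@H]1[C@H](OC(C)=O)[C@]1(O)[C@@H](C)C(=O)O[C@H]1C(=O)O | intermediate
28 | mixed pivalic anhydride of 27 | C=C(Br)CC[C@H](OC(C)=O)[C@@]1(C)[C@@H](OC(C)=O)C[C@@H](OC(C)=O)[C@]2(CO2)[C@@H]1[C@H](OC(C)=O)[C@]1(O)[C@@H](C)C(=O)O[C@H]1C(=O)OC(=O)C(C)(C)C | intermediate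
29 | 6-oxo-5(16)-ene briarane | C=C1CC[C@H](OC(C)=O)[C@@]2(C)[C@@H](OC(C)=O)C[C@@H](OC(C)=O)[C@]3(CO3)[C@@H]2[C@H](OC(C)=O)[C@]2(O)[C@@H](C)C(=O)O[C@H]2C1=O | intermediate
30 | (6R)-allylic alcohol | C=C1CC[C@H](OC(C)=O)[C@@]2(C)[C@@H](OC(C)=O)C[C@@H](OC(C)=O)[C@]3(CO3)[C@@H]2[C@H](OC(C)=O)[C@]2(O)[C@@H](C)C(=O)O[C@H]2[C@@H]1O | intermediate
31 | CNP0349227.2, (1S,2S,6S,7R,8R,9S,10S,11R,12R,14S,17R) | C=C1CC[C@H](OC(C)=O)[C@@]2(C)[C@@H](OC(C)=O)C[C@@H](OC(C)=O)[C@]3(CO3)[C@@H]2[C@H](OC(C)=O)[C@]2(O)[C@@H](C)C(=O)O[C@H]2[C@H]1Cl | target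

**Total step count:** 21.
**Longest linear sequence:** 16 (steps 1–7 and 13–21).

**Three steps most likely to fail**

- **Step 6 (cyclobutane fragmentation).** The cation may be trapped instead of eliminating, or the bromoketone may scramble. The fallback sets out from 9 and splits the one-pot acetolysis into separate events.
  - Ac2O with catalytic Sc(OTf)3 exchanges the silyl ether to give the pinane bromoketone C2 acetate F1.
  - Dry HCl in AcOH opens the cyclobutane with chloride capture to the C14 2-chloropropan-2-yl ketone F2.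
  - Dehydrochlorination on neutral alumina gives the isopropenyl group.
  - The route is rejoined at 11.

- **Step 13 (aldol between a neopentyl enol silane and an α-quaternary aldehyde).** Low reactivity or the wrong C9 epimer is possible. The fallback sets out from 13 and 19 and drops the enol silane/Lewis acid mode. A SmI2-mediated Reformatsky-type aldol (THF, −78 °C) is used instead, in which the samarium(III) enolate made directly from the bromide is chelated to the aldehyde and 8-OH in a closed transition state. It comes back at 21, which is acetylated as before. No new compound is made (F0).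

- **Step 19 (new cathodic Ni acyl–alkenyl macrocyclisation).** Risks are acyl–Ni decarbonylation, β-lactonisation of the activated acid by 8-OH, and oligomers. The fallback sets out from 27 and uses only known chemistry.
  - BH3·THF reduces the acid to the C6 primary alcohol F3.
  - Dess–Martin oxidation gives the C6 aldehyde F4.
  - Stoichiometric CrCl2/cat. NiCl2 Nozaki–Hiyama–Kishi macrocyclisation (DMSO/THF, high dilution) gives the C6-epimeric macrocyclic allylic alcohols F5.
  - Dess–Martin oxidation brings the route back at 29.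

**Further compounds**
F1 | step 6 | pinane C10-bromoketone C2 acetate | C=C(Br)CC[C@H](OC(C)=O)[C@@]1(C)[C@@H]2C[C@@H](C2(C)C)C(=O)[C@@H]1Br
F2 | step 6 | monocyclic C14 (2-chloropropan-2-yl) C10-bromo C11-ketone, C2 acetate | C=C(Br)CC[C@H](OC(C)=O)[C@@]1(C)[C@@H](C(C)(C)Cl)CCC(=O)[C@@H]1Br
F0 | step 13 | none | none
F3 | step 19 | seco C6 primary alcohol | C=C(Br)CC[C@H](OC(C)=O)[C@@]1(C)[C@@H](OC(C)=O)C[C@@H](OC(C)=O)[C@]2(CO2)[C@@H]1[C@H](OC(C)=O)[C@]1(O)[C@@H](C)C(=O)O[C@H]1CO
F4 | step 19 | seco C6 aldehyde | C=C(Br)CC[C@H](OC(C)=O)[C@@]1(C)[C@@H](OC(C)=O)C[C@@H](OC(C)=O)[C@]2(CO2)[C@@H]1[C@H](OC(C)=O)[C@]1(O)[C@@H](C)C(=O)O[C@H]1C=O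
F5 | step 19 | macrocyclic allylic alcohols, C6 epimers | C=C1CC[C@H](OC(C)=O)[C@@]2(C)[C@@H](OC(C)=O)C[C@@H](OC(C)=O)[C@]3(CO3)[C@@H]2[C@H](OC(C)=O)[C@]2(O)[C@@H](C)C(=O)O[C@H]2C1O
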